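## Retrosynthetic overview

1. The target comes from one Lewis-acid unmasking (two MOM ethers plus the buttressed C5-OMe) of a fully protected chalcone. That chalcone comes from a Claisen–Schmidt union of an (R)-6-acetyl-5,7-dimethoxychromane with 2,4-bis(methoxymethoxy)benzaldehyde, itself made from 2,4-dihydroxybenzaldehyde.
2. The pyran ring, the C4–C3 and O–C2 bonds and the C3 stereocentre all come from one catalytic enantioselective oxa-[4+2]. It joins a dearomatised ortho-quinone methide to one C=C of the C2v-symmetric 2,6-dimethylhepta-2,5-diene, and the untouched C=C becomes the prenyl group.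
3. The ortho-quinone methide comes from a benzylic acetate, made from symmetric 4'-hydroxy-2',6'-dimethoxyacetophenone with CH2O/AcOH. This arene has one phenol and one kind of ortho position, so there is no regiochemical choice.
4. The diene comes from prenyl bromide and isobutenylmagnesium bromide.
5. Ring order: both benzene rings are bought, and the pyran ring is the only ring made (step 3).

Assumption: the sense of induction of the chiral acid in step 3 cannot be predicted. The first run shows which catalyst enantiomer gives the (R)-chromane (checked by chiral HPLC and ECD). Compounds 1, 2 (0.5 M in THF), 4 and 9 are taken as catalogue items.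

## Route

**Step 1**
Reactants: 1 prenyl bromide (1-bromo-3-methylbut-2-ene); 2 2-methylprop-1-enylmagnesium bromide
Product: 3 2,6-dimethylhepta-2,5-diene
Conditions: CuI (5 mol %), THF, −30 °C → rt; distil
Reagents that add atoms: none
Why: This is a copper-catalysed allyl–vinyl Grignard cross-coupling, and it goes SN2 rather than SN2' because the γ-carbon of the prenyl halide is fully substituted, giving the skipped, symmetric diene.

**Step 2**
Reactants: 4 1-(4-hydroxy-2,6-dimethoxyphenyl)ethan-1-one
Product: 6 (3-acetyl-6-hydroxy-2,4-dimethoxyphenyl)methyl acetate, via benzylic alcohol 5 (not isolated)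
Conditions: 37 % aq CH2O (1.05 equiv), NaOAc, AcOH, 80 °C
Reagents that add atoms: formaldehyde C=O; acetic acid CC(=O)O
Why: This is a Lederer–Manasse ortho-hydroxymethylation followed by acetolysis of the activated benzylic alcohol, and because the two ortho positions of 4 are equivalent and the para position carries the acetyl group, only one mono-adduct can form, with limiting CH2O holding back the bis-adduct.

**Step 3 (key step)**
Reactants: 6 (3-acetyl-6-hydroxy-2,4-dimethoxyphenyl)methyl acetate; 3 2,6-dimethylhepta-2,5-diene (5 equiv, excess recovered)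
Product: 8 (3R)-6-acetyl-5,7-dimethoxy-2,2-dimethyl-3-(3-methylbut-2-enyl)chromane, via ortho-quinone methide 7 (not isolated)
Conditions: IDPi (BINOL-derived N,N'-bis(triflyl)imidodiphosphorimidate, 3,3'-aryl = 3,5-(CF3)2C6H3, 5 mol %; whichever enantiomer leads to the 3R chromane), toluene, −40 °C
Reagents that add atoms: none
Why: Proposed new method: the confined strong chiral Brønsted acid ionises the electron-rich benzylic acetate to the dearomatised ortho-quinone methide 7, held as a hydrogen-bonded ion pair in the catalyst pocket, and one of the two equivalent trisubstituted C=C bonds of the symmetric diene adds in an asynchronous inverse-electron-demand oxa-[4+2] (CH2 to the =CH carbon, O to the CMe2 carbon, Markovnikov polarity), so C3 is fixed as R by enantioface selection at the C–C bond-forming event and cannot be lost afterwards because C2 carries two identical methyl groups, with rearomatisation driving ring closure; the closest known reaction types are racemic thermal ortho-quinone methide/terpene hetero-Diels–Alder reactions and chiral phosphoric or imidodiphosphoric acid-catalysed ortho-quinone methide [4+2] cycloadditions with styrenes and with tethered unactivated alkenes.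

**Step 4**
Reactants: 9 2,4-dihydroxybenzaldehyde
Product: 10 2,4-bis(methoxymethoxy)benzaldehyde
Conditions: NaH (2.5 equiv), MOMCl (2.5 equiv), DMF, 0 °C → rt
Reagents that add atoms: chloromethyl methyl ether COCCl
Why: This is a Williamson-type O-alkylation of both sodium phenoxides, where full deprotonation also frees the chelated 2-OH, and it removes the phenoxide deactivation of the aldehyde before the aldol step.

**Step 5**
Reactants: 8 (3R)-6-acetyl-5,7-dimethoxy-2,2-dimethyl-3-(3-methylbut-2-enyl)chromane; 10 2,4-bis(methoxymethoxy)benzaldehyde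
Product: 11 (E)-3-[2,4-bis(methoxymethoxy)phenyl]-1-[(3R)-5,7-dimethoxy-2,2-dimethyl-3-(3-methylbut-2-enyl)chroman-6-yl]prop-2-en-1-one
Conditions: KOH, EtOH/H2O, rt, 24–48 h
Reagents that add atoms: none
Why: In this Claisen–Schmidt condensation only 8 can enolise and only 10 is an aldehyde, E1cB dehydration gives the thermodynamic E-enone, there is no free 2'-OH to close a flavanone, and C3 has no acidic hydrogen, so its configuration is untouched.

**Step 6**
Reactants: 11 protected chalcone
Product: 12 (E)-3-(2,4-dihydroxyphenyl)-1-[(3R)-5-hydroxy-7-methoxy-2,2-dimethyl-3-(3-methylbut-2-enyl)chroman-6-yl]prop-2-en-1-one (target)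
Conditions: BCl3 (4 equiv), CH2Cl2, −78 → −20 °C; ice-water quench, immediate extraction
Reagents that add atoms: none
Why: In this chelation-directed Lewis-acid ether cleavage, BCl3 locks onto the ketone and removes just one flanking O-methyl group (the O–B–O chelate then blocks the second), preferentially the C5-OMe that is twisted out of plane between C4H2 and the acyl group, while the two acetal-type MOM ethers go faster still, and the isolated prenyl C=C, the E-enone and the electron-poor pyran oxygen (para to the complexed carbonyl, so no ionisation at C2 and no scrambling of C3) survive at low temperature.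

## Compound list

| No. | Name | SMILES | Role |
|---|---|---|---|
| 1 | prenyl bromide | CC(C)=CCBr | starting material |
| 2 | 2-methylprop-1-enylmagnesium bromide | CC(C)=C[Mg]Br | starting material |
| 3 | 2,6-dimethylhepta-2,5-diene | CC(C)=CCC=C(C)C | intermediate |
| 4 | 1-(4-hydroxy-2,6-dimethoxyphenyl)ethan-1-one | CC(=O)c1c(OC)cc(O)cc1OC | starting material |
| 5 | 1-[4-hydroxy-3-(hydroxymethyl)-2,6-dimethoxyphenyl]ethan-1-one | CC(=O)c1c(OC)cc(O)c(CO)c1OC | intermediate (not isolated) |
| 6 | (3-acetyl-6-hydroxy-2,4-dimethoxyphenyl)methyl acetate | CC(=O)OCc1c(O)cc(OC)c(C(C)=O)c1OC | intermediate |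
| 7 | 4-acetyl-3,5-dimethoxy-6-methylidenecyclohexa-2,4-dien-1-one (ortho-quinone methide) | C=C1C(=O)C=C(OC)C(C(C)=O)=C1OC | intermediate (not isolated) |
| 8 | (3R)-6-acetyl-5,7-dimethoxy-2,2-dimethyl-3-(3-methylbut-2-enyl)chromane | COc1cc2c(c(OC)c1C(C)=O)C[C@@H](CC=C(C)C)C(C)(C)O2 | intermediate |
| 9 | 2,4-dihydroxybenzaldehyde | O=Cc1ccc(O)cc1O | starting material |
| 10 | 2,4-bis(methoxymethoxy)benzaldehyde | COCOc1ccc(C=O)c(OCOC)c1 | intermediate |
| 11 | (E)-3-[2,4-bis(methoxymethoxy)phenyl]-1-[(3R)-5,7-dimethoxy-2,2-dimethyl-3-(3-methylbut-2-enyl)chroman-6-yl]prop-2-en-1-one | COc1cc2c(c(OC)c1C(=O)/C=C/c1ccc(OCOC)cc1OCOC)C[C@@H](CC=C(C)C)C(C)(C)O2 | intermediate |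
| 12 | (E)-3-(2,4-dihydroxyphenyl)-1-[(3R)-5-hydroxy-7-methoxy-2,2-dimethyl-3-(3-methylbut-2-enyl)chroman-6-yl]prop-2-en-1-one | COc1cc2c(c(O)c1C(=O)/C=C/c1ccc(O)cc1O)C[C@@H](CC=C(C)C)C(C)(C)O2 | target |

## Step count and fallbacks

Total step count: 6.
Longest linear sequence: 4 steps (4 → 6 → 8 → 11 → 12, that is steps 2, 3, 5 and 6).

The three steps most likely to fail are steps 3, 6 and 2.

**Step 3.** The risks are the enantioselectivity of an intermolecular cycloaddition with an unactivated alkene, and self-condensation of 7.
- The fallback sets out from 4 and comes back at 8. It drops the cycloaddition and takes the stereocentre from the chiral pool.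
- Iodinate 4 with NIS (MeCN, 0 °C) to give 1-(4-hydroxy-3-iodo-2,6-dimethoxyphenyl)ethan-1-one F1.
- Take (S)-lavandulol F2, which is a pheromone-trade chemical or can be obtained by lipase resolution of the commercial racemate.
- Convert it with I2/PPh3/imidazole into (S)-lavandulyl iodide F3, then with Zn dust/LiCl in THF into (S)-lavandulylzinc iodide F4.
- Negishi coupling of F1 with F4 (2.2 equiv, Pd(OAc)2/CPhos, THF) gives 1-{4-hydroxy-2,6-dimethoxy-3-[(2R)-5-methyl-2-(prop-1-en-2-yl)hex-4-enyl]phenyl}ethan-1-one F5.
- Catalytic p-TsOH in CH2Cl2 then adds the phenol to the isopropenyl group in the Markovnikov sense and closes the pyran ring to 8.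
- The stereocentre is never touched. The descriptor changes from S to R only because the CIP priorities change.

**Step 6.** The risks are C5-OMe versus C7-OMe selectivity, and exposure of the prenyl group and the 2-hydroxychalcone to BCl3.
- The fallback sets out from 8 and comes back at 12. It separates the demethylation from the MOM removal.
- Treat ketone 8 itself with BCl3 (1.2 equiv, −78 °C) to give (3R)-6-acetyl-5-hydroxy-7-methoxy-2,2-dimethyl-3-(3-methylbut-2-enyl)chromane F6.
- At this stage the regiochemistry can be assigned by HMBC/NOE. The wrong phenol can be removed by chromatography and recycled to 8 by re-methylation.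
- Condense F6 with 10 (KOH, EtOH) to give (E)-3-[2,4-bis(methoxymethoxy)phenyl]-1-[(3R)-5-hydroxy-7-methoxy-2,2-dimethyl-3-(3-methylbut-2-enyl)chroman-6-yl]prop-2-en-1-one F7.
- Finish with a Brønsted-acid acetal exchange (dilute HCl, MeOH, rt) to reach 12. These conditions cannot cleave an aryl methyl ether.

**Step 2.** The risks are mono- versus bis-acetoxymethylation, diarylmethane formation, and the lability of 6.
- The fallback sets out from 4 and comes back at 5. It installs the carbon at the aldehyde oxidation level, which switches the ring off after one substitution.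
- Magnesium-mediated ortho-formylation of 4 (MgCl2, Et3N, paraformaldehyde, MeCN, reflux) gives 3-acetyl-6-hydroxy-2,4-dimethoxybenzaldehyde F8.
- NaBH4 (MeOH, 0 °C) reduces the aldehyde in preference to the hindered ketone and gives isolated 5.
- Compound 5 is used in place of 6 under the step 3 conditions with 4 Å molecular sieves. It loses water to give the same intermediate 7, and then 8.

## Further compounds

F1 | step 3 | 1-(4-hydroxy-3-iodo-2,6-dimethoxyphenyl)ethan-1-one | CC(=O)c1c(OC)cc(O)c(I)c1OC
F2 | step 3 | (S)-lavandulol | OC[C@@H](CC=C(C)C)C(C)=C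
F3 | step 3 | (S)-lavandulyl iodide | IC[C@@H](CC=C(C)C)C(C)=C
F4 | step 3 | (S)-lavandulylzinc iodide | I[Zn]C[C@@H](CC=C(C)C)C(C)=C
F5 | step 3 | 1-{4-hydroxy-2,6-dimethoxy-3-[(2R)-5-methyl-2-(prop-1-en-2-yl)hex-4-enyl]phenyl}ethan-1-one | CC(=O)c1c(OC)cc(O)c(C[C@@H](CC=C(C)C)C(C)=C)c1OC
F6 | step 6 | (3R)-6-acetyl-5-hydroxy-7-methoxy-2,2-dimethyl-3-(3-methylbut-2-enyl)chromane | COc1cc2c(c(O)c1C(C)=O)C[C@@H](CC=C(C)C)C(C)(C)O2
F7 | step 6 | (E)-3-[2,4-bis(methoxymethoxy)phenyl]-1-[(3R)-5-hydroxy-7-methoxy-2,2-dimethyl-3-(3-methylbut-2-enyl)chroman-6-yl]prop-2-en-1-one | COc1cc2c(c(O)c1C(=O)/C=C/c1ccc(OCOC)cc1OCOC)C[C@@H](CC=C(C)C)C(C)(C)O2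
F8 | step 2 | 3-acetyl-6-hydroxy-2,4-dimethoxybenzaldehyde | CC(=O)c1c(OC)cc(O)c(C=O)c1OC
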